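## The problem

Compound 24 is (+)-lariciresinol (21) esterified with isovaleric acid (22) at its only aliphatic hydroxyl. The core is one oxolane (O1, C2, C3, C4, C5) with a 4-hydroxy-3-methoxyphenyl group on C2, the acyloxymethyl arm on C3 and a 4-hydroxy-3-methoxybenzyl group on C4. The three contiguous stereocentres are 2S,3R,4R, that is 2,3-trans and 3,4-cis. C2 is the only centre flanked by an oxygen and an arene, so it can be made reliably by carbonyl addition and can then steer C3 and C4 if these arise in a ring-closing event. Three groups limit the chemistry. The C2–O1 linkage is a para-oxygenated benzylic ether: acid ionises it (epimerisation, Friedel–Crafts closure onto the other arene), quinone oxidants take its hydride, and prolonged hydrogenolysis cleaves it. The isovalerate does not survive hydroxide, hydride or organometallic reagents, and the free phenols are easily oxidised. The feature that opens a short route is that the ring bond C3–C4 and the bond from the exocyclic C4 methylene to its arene are 1,3-related, while O1, C5, C4 and that methylene together are simply an allyl ether on the C2 oxygen. A radical at C3 therefore closes 5-exo onto that allyl group to form the oxolane and leaves the unpaired electron on exactly the carbon that must be joined to the second arene. Because C3 passes through a planar radical, only C2 has to be built with absolute control.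

## Retrosynthesis

The first cut is the acyl C–O bond of the ester, giving 21 and isovaleric acid 22. Carrying the ester further back would expose it to hydroperoxide, sodium hydride and zinc. Protecting the C3 arm orthogonally, so that it could be acylated before the phenols are freed, was examined and set aside. A 4-methoxybenzyl ether is removed by quinone oxidants or acid, and both attack the C2–O1 linkage, which is itself a dialkoxybenzyl ether. A silyl ether would sit 1,3 to the alkoxide that has to be allylated and could migrate to it. The forward reaction therefore has to esterify one primary alcohol beside two free phenols, which a Mitsunobu reaction does because only the carboxylic acid is acidic enough to act as the nucleophile.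

The three O–H bonds of 21 are traced back to benzyl ethers in 20. One protecting group for all three oxygens keeps the early steps simple: benzyl ethers are inert to boron enolates, hydroperoxide, sodium hydride and low-valent nickel, and they leave without acid or oxidant. The forward step must hydrogenolyse three benzyl ethers, one of them aliphatic, without cleaving the benzylic C2–O1 bond.

In 20 the ring bond C3–C4 and the bond between the C4 methylene and its arene are cut together, leading to the N-hydroxyphthalimide ester 15 and the aryl iodide 17. The neighbouring cuts are weaker. Opening C2–O1 leads to a benzylic cation whose closure sets C2 only thermodynamically and invites Friedel–Crafts reaction. Cutting C2–C3 and C4–C5 as a cycloaddition leaves C4 with the wrong substituent. Cutting only the aryl–CH2 bond leaves the ring and two stereocentres to be made separately. The double cut removes the ring, two of the three stereocentres and one arene at once, and 15 is an open chain with a single stereocentre that matters. The forward reaction has to generate the C3 radical, close it 5-exo onto the O-allyl group faster than it is captured, and couple the resulting primary radical with an arylnickel species.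

The N–O ester bond of 15 goes back to the acid 13, and the O-allyl bond of 13 to the hydroxy acid 11 and allyl bromide 12. The allyl group supplies C5, C4 and the exocyclic methylene of the target. Etherification is placed at the acid stage on purpose: the alkoxide of a β-hydroxy ester or imide can fragment by retro-aldol or eliminate, whereas the alkoxide of a carboxylate has no such path. The benzyl ether on the arm cannot migrate.

The hydroxy acid 11 is cut between its C2 and C3 (the later oxolane C3 and C2), by way of the imide 9, to the acyl oxazolidinone 6 and O-benzylvanillin 2. An Evans syn aldol sets the carbinol centre with absolute control; the second centre it creates is the one erased in the radical step. A Morita–Baylis–Hillman route to the same oxidation pattern was considered and dropped, because electron-rich benzaldehydes react sluggishly there and a resolution would discard half the material. Compound 6 comes from 3-(benzyloxy)propanoic acid 3 and the oxazolidinone 4, 2 from vanillin 1, and 17 from 4-iodo-2-methoxyphenol 16, each in one standard step.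

## Roads not taken

Alternative 1: The cut goes through C3–C4 and both benzylic C–O bonds at once.
- **Forward step:** Anodic one-electron oxidation of 5-bromoconiferyl alcohol A1 would give phenoxyl radicals that pair at their β-carbons. Each quinone methide would be trapped by the hydroxymethyl group of the other half, giving the cis-fused 5,5'-dibromopinoresinol A2 in one operation. Hydrogenolysis over Pd/C would then remove both bromines and open one benzylic C–O bond to reach 21.
- **Merits:** No protecting groups are needed, the relative configuration of all ring centres comes from the bicycle, and the sequence is clearly shorter than the chosen one.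
- **Weak points:** Radical pairing has no element of absolute control, so A2 forms as the racemate and the single enantiomer would require a late resolution. Other coupling modes compete even with the 5-positions blocked. The ring opening must stop after exactly one of two equivalent C–O bonds while two aryl bromides are also reduced.
- **Comparison:** The chosen plan sets against the shorter length that absolute configuration is fixed in step 3 without loss of half the material, and that no statistical ring opening is needed. It shares one weakness, since step 9 must also spare a benzylic C–O bond under hydrogen.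

Alternative 2: The cut removes C2–C3 and C4–C5 together.
- **Forward step:** CsF would release a non-stabilised carbonyl ylide built on the aldehyde carbon of 2. Its cycloaddition across the C=C bond of the menthyloxy butenolide A3, anti to the acetal substituent, would give the cis-fused lactone A4 with the aryl group exo.
- **Merits:** The oxolane and all three of its stereocentres arise in one concerted step under auxiliary control; cis fusion gives 3,4-cis and the exo aryl gives 2,3-trans. There is no race between ring closure and capture as in step 8, and in this respect the cycloaddition is the safer ring-forming step.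
- **Weak points:** The orientation of the unsymmetrical ylide must be right. More seriously, C4 emerges carrying an acetal carbon instead of an arylmethyl group. That requires hydrolysis, addition of an aryl-metal reagent and removal of the new benzylic oxygen beside the equally benzylic C2–O1 bond, plus reduction of the lactone carbon to the C3 arm. About five steps follow before the ester can be attached.
- **Comparison:** The chosen plan attaches the second arene in the ring-forming step itself, so nothing has to be deoxygenated next to C2–O1 and only two steps follow the ring closure.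

Alternative 3: The cuts are the bond from C4 to its exocyclic benzylic carbon and the C2–C3 bond, with C2–O1 left for a later etherification.
- **Forward step:** The lithiated dithiane A6 would add to the menthyloxy butenolide A5 anti to the acetal substituent, and the lactone enolate would be trapped by 2 to give the all-trans lactone A7 as carbinol epimers. Desulfurisation over Raney Ni, hydride reduction to a triol and acid-promoted closure of C2–O1 would follow.
- **Merits:** Both C–C bonds and the C3 and C4 configurations are made in one flask by long-established reaction types, and the trans lactone translates into the 3,4-cis oxolane. The C3 arm emerges as a free primary alcohol while both phenols are still benzylated, so the ester goes on by plain acylation and only aryl benzyl ethers remain for hydrogenolysis. Here it is better than the chosen plan, which needs a chemoselective esterification of 21 and a hydrogenolysis that includes a slow aliphatic benzyl ether.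
- **Weak points:** Ring closure by ionising the benzylic carbinol is the same reactivity that leads to Friedel–Crafts closure onto the electron-rich arene of the C4 side chain, and it sets C2 only thermodynamically. Desulfurisation must spare two benzyl ethers and a benzylic alcohol. Dithiane and chiral butenolide are used stoichiometrically, and the step count is no lower.
- **Comparison:** The chosen plan fixes C2 kinetically in the aldol, has no cationic step, and makes the last C–C bond catalytically from a separate aryl iodide that can be varied.

Key step: step 8

Assumption: 3, 4 and 16 are taken as purchasable, and any epimerisation at the carbon α to the carboxyl group of 13 and 15 is without consequence because that carbon becomes the radical in step 8; these compounds are drawn with the configuration delivered by the aldol.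

Step 1
Reactants: 1 vanillin
Product: 2 4-(benzyloxy)-3-methoxybenzaldehyde (O-benzylvanillin)
Conditions: BnBr, K2CO3, DMF, rt
Reagents that add atoms: benzyl bromide, BrCc1ccccc1
Why: Williamson etherification of the phenoxide with a benzylic bromide; the aldehyde is untouched and no stereocentre is involved.

Step 2
Reactants: 3 3-(benzyloxy)propanoic acid; 4 (4S)-4-benzyl-1,3-oxazolidin-2-one
Product: 6 (4S)-4-benzyl-3-[3-(benzyloxy)propanoyl]-1,3-oxazolidin-2-one, via mixed pivalic anhydride 5 (not isolated)
Conditions: t-BuCOCl, Et3N, THF, −20 °C; then LiCl, 4, −20 °C → rt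
Reagents that add atoms: none
Why: N-acylation of the oxazolidinone through the mixed anhydride, which the lithium-activated carbamate attacks at the less hindered carbonyl; this one-flask procedure avoids an acid chloride and strong base.

Step 3
Reactants: 6 (4S)-4-benzyl-3-[3-(benzyloxy)propanoyl]-1,3-oxazolidin-2-one; 2 4-(benzyloxy)-3-methoxybenzaldehyde
Product: 9 (4S)-4-benzyl-3-[(2S,3S)-2-(benzyloxymethyl)-3-(4-benzyloxy-3-methoxyphenyl)-3-hydroxypropanoyl]-1,3-oxazolidin-2-one, via Z-boron enolate 7 (not isolated), via boron aldolate 8 (not isolated)
Conditions: n-Bu2BOTf, i-Pr2NEt, CH2Cl2, −78 °C; then 2, −78 → 0 °C; then pH 7 buffer, MeOH, 30% H2O2, 0 °C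
Reagents that add atoms: none
Why: Evans syn aldol: the Z-boron enolate 7 reacts through a closed chair transition state on the face away from the benzyl group of the auxiliary, which sets the carbinol carbon as S (the future oxolane C2) together with an incidental 2S centre. The covalent boron enolate of a β-alkoxy imide is not basic enough to expel benzyloxide at low temperature, and enolates of this imide class are known to be alkylated without loss of the β-alkoxy group.

Step 4
Reactants: 9 (4S)-4-benzyl-3-[(2S,3S)-2-(benzyloxymethyl)-3-(4-benzyloxy-3-methoxyphenyl)-3-hydroxypropanoyl]-1,3-oxazolidin-2-one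
Product: 11 (2S,3S)-2-(benzyloxymethyl)-3-(4-benzyloxy-3-methoxyphenyl)-3-hydroxypropanoic acid, via peroxy acid 10 (not isolated)
Conditions: LiOH·H2O, 30% H2O2, THF–H2O (3:1), 0 °C; then aq. Na2SO3; then 1 M HCl to pH 2–3, 0 °C
Reagents that add atoms: hydrogen peroxide, OO
Why: Hydroperoxide cleavage of the N-acyl oxazolidinone at the exocyclic carbonyl, followed by sulfite reduction of the peroxy acid 10. The conditions are too mild for retro-aldol or for epimerisation of the benzylic carbinol, and the auxiliary 4 is recovered.

Step 5
Reactants: 11 (2S,3S)-2-(benzyloxymethyl)-3-(4-benzyloxy-3-methoxyphenyl)-3-hydroxypropanoic acid; 12 allyl bromide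
Product: 13 (2S,3S)-3-(allyloxy)-2-(benzyloxymethyl)-3-(4-benzyloxy-3-methoxyphenyl)propanoic acid
Conditions: NaH (2.5 equiv), THF, 0 °C; then 12 (1.3 equiv), n-Bu4NI (cat.), 0 °C → rt; then 1 M HCl to pH 3, 0 °C
Reagents that add atoms: none
Why: Williamson etherification of the dianion: in THF the alkoxide is the only strong nucleophile, and because the carbonyl is a carboxylate neither retro-aldol nor β-elimination has a feasible leaving enolate. The benzylic stereocentre is not touched.

Step 6
Reactants: 13 (2S,3S)-3-(allyloxy)-2-(benzyloxymethyl)-3-(4-benzyloxy-3-methoxyphenyl)propanoic acid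
Product: 15 1,3-dioxoisoindolin-2-yl (2S,3S)-3-(allyloxy)-2-(benzyloxymethyl)-3-(4-benzyloxy-3-methoxyphenyl)propanoate, via O-acylisourea 14 (not isolated)
Conditions: N-hydroxyphthalimide, i-PrN=C=N-i-Pr, DMAP (5 mol%), CH2Cl2, 0 °C → rt
Reagents that add atoms: N-hydroxyphthalimide, O=C1c2ccccc2C(=O)N1O
Why: Carbodiimide (Steglich-type) esterification gives the redox-active ester. Catalytic DMAP and low temperature keep β-elimination of the activated ester in check, and epimerisation at the α-carbon would be harmless.

Step 7
Reactants: 16 4-iodo-2-methoxyphenol
Product: 17 1-(benzyloxy)-4-iodo-2-methoxybenzene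
Conditions: BnBr, K2CO3, DMF, rt
Reagents that add atoms: benzyl bromide, BrCc1ccccc1
Why: Williamson etherification of the phenoxide; the aryl iodide is inert to carbonate at room temperature.

Step 8
Reactants: 15 1,3-dioxoisoindolin-2-yl (2S,3S)-3-(allyloxy)-2-(benzyloxymethyl)-3-(4-benzyloxy-3-methoxyphenyl)propanoate; 17 1-(benzyloxy)-4-iodo-2-methoxybenzene
Product: 20 (2S,3R,4R)-3-(benzyloxymethyl)-2-(4-benzyloxy-3-methoxyphenyl)-4-(4-benzyloxy-3-methoxybenzyl)oxolane, via secondary C3 radical 18 (not isolated), via cyclised primary radical 19 (not isolated)
Conditions: NiBr2·MeOCH2CH2OMe (10 mol%), 4,4'-di-tert-butyl-2,2'-bipyridine (10 mol%), Zn (2 equiv), 17 (1.5 equiv), DMA (0.05 M), 25 °C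
Reagents that add atoms: none
Why: Zinc reduces the nickel salt to zerovalent nickel, which adds oxidatively to 17 to give an arylnickel iodide of divalent nickel, while electron transfer to the phthalimide ester 15 releases phthalimide anion and CO2 and leaves the secondary radical 18. Radical 18 closes 5-exo-trig onto the allyl ether (C3–C4 bond, oxolane ring) to the primary radical 19, which the arylnickel species captures; reductive elimination from trivalent nickel forms the CH2–aryl bond and zinc returns the catalyst. The closest known reaction type is the nickel-catalysed reductive cross-electrophile coupling of N-hydroxyphthalimide esters with aryl iodides, in which alkene-tethered radicals cyclise before they couple, together with the analogous cyclisation–arylation of β-halo allyl ethers. Ring closure should go through a chair-like transition state with the C2 aryl group pseudo-equatorial, which places the new C4 methylene trans to it. The benzyloxymethyl group on the radical carbon turns away from the aryl group, so C3 should end trans to C2 and cis to C4; both new centres are thus set by the existing S centre at C2, and the α-configuration of 15 is erased in the planar radical. The step needs ring closure to outrun bimolecular capture of 18 by nickel: the ether oxygen in the chain makes this closure fast, and low catalyst concentration and dilution keep capture slow. The benzyl ethers, the aryl methyl ethers and the allyl C–O bond should be inert to low-valent nickel under these conditions.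

Step 9
Reactants: 20 (2S,3R,4R)-3-(benzyloxymethyl)-2-(4-benzyloxy-3-methoxyphenyl)-4-(4-benzyloxy-3-methoxybenzyl)oxolane
Product: 21 (+)-lariciresinol, 4-[(2S,3R,4R)-4-(4-hydroxy-3-methoxybenzyl)-3-(hydroxymethyl)oxolan-2-yl]-2-methoxyphenol
Conditions: H2 (1 atm), 10% Pd/C, EtOAc–EtOH (1:1), rt, stopped at full conversion
Reagents that add atoms: none
Why: Catalytic hydrogenolysis of three benzyl ethers; the aryl ethers fall first, and in a neutral solvent at one atmosphere the hindered secondary C2–O1 ether should be cleaved more slowly than the primary benzyl ether if the reaction is stopped in time. No stereocentre is affected.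

Step 10
Reactants: 21 (+)-lariciresinol; 22 isovaleric acid
Product: 24 (+)-9'-isovaleroxylariciresinol, [(2S,3R,4R)-2-(4-hydroxy-3-methoxyphenyl)-4-(4-hydroxy-3-methoxybenzyl)oxolan-3-yl]methyl 3-methylbutanoate, via alkoxyphosphonium isovalerate 23 (not isolated)
Conditions: 22 (1.1 equiv), PPh3, i-PrO2CN=NCO2i-Pr, THF, 0 °C → rt
Reagents that add atoms: none
Why: Mitsunobu esterification: the primary alcohol is activated as the alkoxyphosphonium 23 and displaced at its methylene by isovalerate, the only pronucleophile acidic enough to be deprotonated by the betaine in preference to the phenols, so the phenols should stay free. Substitution at a methylene leaves all three stereocentres untouched.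

Compound list

1 | vanillin (4-hydroxy-3-methoxybenzaldehyde) | COc1cc(C=O)ccc1O | starting material
2 | 4-(benzyloxy)-3-methoxybenzaldehyde (O-benzylvanillin) | COc1cc(C=O)ccc1OCc1ccccc1 | intermediate
3 | 3-(benzyloxy)propanoic acid | OC(=O)CCOCc1ccccc1 | starting material
4 | (4S)-4-benzyl-1,3-oxazolidin-2-one | O=C1OC[C@H](Cc2ccccc2)N1 | starting material
5 | 3-(benzyloxy)propanoic pivalic anhydride (not isolated) | CC(C)(C)C(=O)OC(=O)CCOCc1ccccc1 | intermediate
6 | (4S)-4-benzyl-3-[3-(benzyloxy)propanoyl]-1,3-oxazolidin-2-one | O=C1OC[C@H](Cc2ccccc2)N1C(=O)CCOCc1ccccc1 | intermediate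
7 | (Z)-dibutylboron enolate of 6 (not isolated) | O=C1OC[C@H](Cc2ccccc2)N1/C(OB(CCCC)CCCC)=C/COCc1ccccc1 | intermediate
8 | O-dibutylboryl aldolate of 9 (not isolated) | O=C1OC[C@H](Cc2ccccc2)N1C(=O)[C@@H](COCc1ccccc1)[C@H](OB(CCCC)CCCC)c1ccc(OCc2ccccc2)c(OC)c1 | intermediate
9 | (4S)-4-benzyl-3-[(2S,3S)-2-(benzyloxymethyl)-3-(4-benzyloxy-3-methoxyphenyl)-3-hydroxypropanoyl]-1,3-oxazolidin-2-one | O=C1OC[C@H](Cc2ccccc2)N1C(=O)[C@@H](COCc1ccccc1)[C@H](O)c1ccc(OCc2ccccc2)c(OC)c1 | intermediate
10 | (2S,3S)-2-(benzyloxymethyl)-3-(4-benzyloxy-3-methoxyphenyl)-3-hydroxypropaneperoxoic acid (not isolated) | COc1cc([C@@H](O)[C@H](COCc2ccccc2)C(=O)OO)ccc1OCc1ccccc1 | intermediate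
11 | (2S,3S)-2-(benzyloxymethyl)-3-(4-benzyloxy-3-methoxyphenyl)-3-hydroxypropanoic acid | COc1cc([C@@H](O)[C@H](COCc2ccccc2)C(=O)O)ccc1OCc1ccccc1 | intermediate
12 | allyl bromide (3-bromoprop-1-ene) | C=CCBr | starting material
13 | (2S,3S)-3-(allyloxy)-2-(benzyloxymethyl)-3-(4-benzyloxy-3-methoxyphenyl)propanoic acid | COc1cc([C@@H](OCC=C)[C@H](COCc2ccccc2)C(=O)O)ccc1OCc1ccccc1 | intermediate
14 | O-acylisourea of 13 with N,N'-diisopropylcarbodiimide (not isolated) | COc1cc([C@@H](OCC=C)[C@H](COCc2ccccc2)C(=O)OC(=NC(C)C)NC(C)C)ccc1OCc1ccccc1 | intermediate
15 | 1,3-dioxoisoindolin-2-yl (2S,3S)-3-(allyloxy)-2-(benzyloxymethyl)-3-(4-benzyloxy-3-methoxyphenyl)propanoate | COc1cc([C@@H](OCC=C)[C@H](COCc2ccccc2)C(=O)ON2C(=O)c3ccccc3C2=O)ccc1OCc1ccccc1 | intermediate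
16 | 4-iodo-2-methoxyphenol | COc1cc(I)ccc1O | starting material
17 | 1-(benzyloxy)-4-iodo-2-methoxybenzene | COc1cc(I)ccc1OCc1ccccc1 | intermediate
18 | (1S)-1-(allyloxy)-3-(benzyloxy)-1-(4-benzyloxy-3-methoxyphenyl)propan-2-yl radical (not isolated) | COc1cc([C@@H](OCC=C)[CH]COCc2ccccc2)ccc1OCc1ccccc1 | intermediate
19 | [(3R,4R,5S)-4-(benzyloxymethyl)-5-(4-benzyloxy-3-methoxyphenyl)oxolan-3-yl]methyl radical (not isolated) | [CH2][C@H]1CO[C@H](c2ccc(OCc3ccccc3)c(OC)c2)[C@H]1COCc1ccccc1 | intermediate
20 | (2S,3R,4R)-3-(benzyloxymethyl)-2-(4-benzyloxy-3-methoxyphenyl)-4-(4-benzyloxy-3-methoxybenzyl)oxolane | COc1cc(C[C@H]2CO[C@H](c3ccc(OCc4ccccc4)c(OC)c3)[C@H]2COCc2ccccc2)ccc1OCc1ccccc1 | intermediate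
21 | (+)-lariciresinol, 4-[(2S,3R,4R)-4-(4-hydroxy-3-methoxybenzyl)-3-(hydroxymethyl)oxolan-2-yl]-2-methoxyphenol | COc1cc(C[C@H]2CO[C@H](c3ccc(O)c(OC)c3)[C@H]2CO)ccc1O | intermediate
22 | isovaleric acid (3-methylbutanoic acid) | CC(C)CC(=O)O | starting material
23 | alkoxytriphenylphosphonium isovalerate of 21 (not isolated) | COc1cc(C[C@H]2CO[C@H](c3ccc(O)c(OC)c3)[C@H]2CO[P+](c2ccccc2)(c2ccccc2)c2ccccc2)ccc1O.CC(C)CC(=O)[O-] | intermediate
24 | (+)-9'-isovaleroxylariciresinol, [(2S,3R,4R)-2-(4-hydroxy-3-methoxyphenyl)-4-(4-hydroxy-3-methoxybenzyl)oxolan-3-yl]methyl 3-methylbutanoate | COc1cc(C[C@H]2CO[C@H](c3ccc(O)c(OC)c3)[C@H]2COC(=O)CC(C)C)ccc1O | target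

Total step count: 10. Longest linear sequence: 8 steps (steps 1, 3, 4, 5, 6, 8, 9, 10 from vanillin; equally steps 2, 3, 4, 5, 6, 8, 9, 10 from 3).

Least certain steps

Step 8 (key step). The most likely failure is capture of radical 18 by nickel before ring closure, which would lead to direct arylation at C3 or to β-alkoxide elimination. Further risks are reduction of the radical by hydrogen abstraction from the solvent, reductive homocoupling of 17, and erosion of the trans,cis selectivity. The fallback separates ring closure from arylation and sets out from 15. Light-driven decarboxylative borylation with bis(catecholato)diboron in DMA is a nickel-free radical chain in which the cyclisation competes only with slow borylation; it would give the cyclised catechol boronate F1, which is transesterified in the same flask (pinacol, Et3N) to the pinacol boronate F2. KHF2 in aqueous methanol would convert F2 into the potassium trifluoroborate F3. Suzuki–Miyaura coupling of F3 with 17 (Pd(OAc)2, 2-dicyclohexylphosphino-2',6'-diisopropoxybiphenyl, K2CO3, toluene–H2O, 80 °C) comes back to the route at 20.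

Step 9. The danger is over-reduction: hydrogenolysis of the benzylic C2–O1 bond while the slower aliphatic benzyl ether is still being cleaved, once the para-phenol has been unmasked. The fallback changes the mechanism from surface hydrogenolysis to electron-transfer cleavage. It sets out from 20 and treats it with lithium 4,4'-di-tert-butylbiphenylide in THF at −78 °C. The benzyl groups accept the electron through their unsubstituted phenyl rings, and the aryl ethers become phenoxides, which make the ring arene too electron-rich to be reduced. The fallback returns at 21 without any new isolated compound.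

Step 5. The risks are competing alkylation of the carboxylate, after which the ester alkoxide could fragment by retro-aldol or eliminate, and sluggish etherification of the hindered secondary alkoxide. The fallback etherifies before the auxiliary is removed and without base. It sets out from 9, which with allyl 2,2,2-trichloroacetimidate and catalytic TfOH in cyclohexane–CH2Cl2 at 0 °C would give the O-allyl imide F4. Hydroperoxide cleavage of F4 (LiOH, H2O2, THF–H2O, 0 °C) returns to the route at 13.

Step 10. The risk is loss of chemoselectivity (etherification or acylation at a phenol) or slow displacement at the β-branched methylene. The fallback sets out from 21 and acylates all three hydroxyls (isovaleryl chloride, pyridine, DMAP, CH2Cl2) to the tris(isovalerate) F5. The two aryl esters, far more electrophilic than the alkyl ester, are then removed by aminolysis with pyrrolidine in CH2Cl2 at 0 °C, which arrives at 24.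

Step 3. The risk is β-elimination of benzyloxide from the enolate, or retro-aldol during work-up. The fallback sets the carbinol by ketone reduction and adds the arm afterwards; it sets out from 2.
- Roskamp homologation (methyl diazoacetate, SnCl2 cat., CH2Cl2) would give the β-keto ester F6.
- Transfer hydrogenation with RuCl[(S,S)-TsDPEN](p-cymene) and HCO2H–Et3N would give the (S)-hydroxy ester F7.
- Fráter–Seebach alkylation of its dianion (LDA, 2.2 equiv, THF, −78 → −20 °C, then benzyl chloromethyl ether) would give the anti ester F8.
- Saponification (LiOH, THF–H2O) would give the anti acid F9, the C2 epimer of 11.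
- Because that centre is erased in step 8, F9 is carried through the conditions of step 5 to the anti allyl ether acid F10 and of step 6 to the anti phthalimide ester F11, and the conditions of step 8 bring the sequence back to the route at 20.

Further compounds

F1 | step 8 | 2-{[(3R,4R,5S)-4-(benzyloxymethyl)-5-(4-benzyloxy-3-methoxyphenyl)oxolan-3-yl]methyl}-1,3,2-benzodioxaborole (catechol boronate, not isolated) | B1(Oc2ccccc2O1)C[C@H]3CO[C@H](c4ccc(OCc5ccccc5)c(OC)c4)[C@H]3COCc3ccccc3
F2 | step 8 | 2-{[(3R,4R,5S)-4-(benzyloxymethyl)-5-(4-benzyloxy-3-methoxyphenyl)oxolan-3-yl]methyl}-4,4,5,5-tetramethyl-1,3,2-dioxaborolane (pinacol boronate) | CC1(C)OB(C[C@H]2CO[C@H](c3ccc(OCc4ccccc4)c(OC)c3)[C@H]2COCc2ccccc2)OC1(C)C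
F3 | step 8 | potassium {[(3R,4R,5S)-4-(benzyloxymethyl)-5-(4-benzyloxy-3-methoxyphenyl)oxolan-3-yl]methyl}trifluoroborate | [K+].F[B-](F)(F)C[C@H]1CO[C@H](c2ccc(OCc3ccccc3)c(OC)c2)[C@H]1COCc1ccccc1
F0 | step 9 | none | none
F4 | step 5 | (4S)-3-[(2S,3S)-3-(allyloxy)-2-(benzyloxymethyl)-3-(4-benzyloxy-3-methoxyphenyl)propanoyl]-4-benzyl-1,3-oxazolidin-2-one | O=C1OC[C@H](Cc2ccccc2)N1C(=O)[C@@H](COCc1ccccc1)[C@H](OCC=C)c1ccc(OCc2ccccc2)c(OC)c1
F5 | step 10 | lariciresinol tris(3-methylbutanoate) | COc1cc(C[C@H]2CO[C@H](c3ccc(OC(=O)CC(C)C)c(OC)c3)[C@H]2COC(=O)CC(C)C)ccc1OC(=O)CC(C)C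
F6 | step 3 | methyl 3-(4-benzyloxy-3-methoxyphenyl)-3-oxopropanoate | COC(=O)CC(=O)c1ccc(OCc2ccccc2)c(OC)c1
F7 | step 3 | methyl (3S)-3-(4-benzyloxy-3-methoxyphenyl)-3-hydroxypropanoate | COc1cc([C@@H](O)CC(=O)OC)ccc1OCc1ccccc1
F8 | step 3 | methyl (2R,3S)-2-(benzyloxymethyl)-3-(4-benzyloxy-3-methoxyphenyl)-3-hydroxypropanoate | COc1cc([C@@H](O)[C@@H](COCc2ccccc2)C(=O)OC)ccc1OCc1ccccc1
F9 | step 3 | (2R,3S)-2-(benzyloxymethyl)-3-(4-benzyloxy-3-methoxyphenyl)-3-hydroxypropanoic acid | COc1cc([C@@H](O)[C@@H](COCc2ccccc2)C(=O)O)ccc1OCc1ccccc1
F10 | step 3 | (2R,3S)-3-(allyloxy)-2-(benzyloxymethyl)-3-(4-benzyloxy-3-methoxyphenyl)propanoic acid | COc1cc([C@@H](OCC=C)[C@@H](COCc2ccccc2)C(=O)O)ccc1OCc1ccccc1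
F11 | step 3 | 1,3-dioxoisoindolin-2-yl (2R,3S)-3-(allyloxy)-2-(benzyloxymethyl)-3-(4-benzyloxy-3-methoxyphenyl)propanoate | COc1cc([C@@H](OCC=C)[C@@H](COCc2ccccc2)C(=O)ON2C(=O)c3ccccc3C2=O)ccc1OCc1ccccc1
A1 | alternative 1 | 5-bromoconiferyl alcohol, (E)-2-bromo-4-(3-hydroxyprop-1-enyl)-6-methoxyphenol | COc1cc(/C=C/CO)cc(Br)c1O
A2 | alternative 1 | 5,5'-dibromopinoresinol (needed enantiomer drawn; formed as the racemate) | COc1cc(cc(Br)c1O)[C@H]1OC[C@H]2[C@@H]1CO[C@@H]2c1cc(Br)c(O)c(OC)c1
A3 | alternative 2 | (5S)-5-[(1S,2R,5S)-menthyloxy]furan-2(5H)-one | O=C1O[C@H](O[C@H]2C[C@@H](C)CC[C@@H]2C(C)C)C=C1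
A4 | alternative 2 | 6-(4-benzyloxy-3-methoxyphenyl)-4-menthyloxy-3,7-dioxabicyclo[3.3.0]octan-2-one, aryl exo | COc1cc([C@H]2OC[C@H]3[C@@H]2C(=O)O[C@@H]3O[C@H]4C[C@@H](C)CC[C@@H]4C(C)C)ccc1OCc1ccccc1
A5 | alternative 3 | (5R)-5-[(1R,2S,5R)-menthyloxy]furan-2(5H)-one | O=C1O[C@@H](O[C@@H]2C[C@H](C)CC[C@H]2C(C)C)C=C1
A6 | alternative 3 | 2-(4-benzyloxy-3-methoxyphenyl)-1,3-dithiane | COc1cc(C2SCCCS2)ccc1OCc1ccccc1
A7 | alternative 3 | 3-[(4-benzyloxy-3-methoxyphenyl)(hydroxy)methyl]-4-[2-(4-benzyloxy-3-methoxyphenyl)-1,3-dithian-2-yl]-5-menthyloxyoxolan-2-one, all-trans ring, carbinol epimers | O=C1O[C@@H](O[C@@H]2C[C@H](C)CC[C@H]2C(C)C)[C@H](C3(c4ccc(OCc5ccccc5)c(OC)c4)SCCCS3)[C@H]1C(O)c1ccc(OCc2ccccc2)c(OC)c1
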